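**Strategy.** Everything rests on cutting the C8–C9 bond inside the 7,20-lactone. C8 lies between the lactone carbonyl C7 and the ring D ketone C15, and C9 lies next to C11, which is carried as an amide carbonyl; the two carbons are therefore both enolate carbons, the inner atoms of a 1,4-dicarbonyl array. Oxidising the bis-enolate joins them, closes the six-membered lactone and sets the spiro quaternary C8 and the adjacent C9 in one operation. The precursor is an enantiopure ring A fused to its 6,19-acetal, whose quaternary C10 carries a CH2CONMe2 arm (C9, C11) and a CH2O ester of 2-oxocyclopentanecarboxylic acid (C20, C7, C8, ring D).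

Key step: step 14

Remark 1: atom numbers are those of the ent-kaurane skeleton of the target (ring A = C1–C5 and C10; C18 and C19 on C4; C20 on C10; ring D = C8, C14, C13, C16, C15); "up" is the face of ring A that carries C19, C20 and C6.
Remark 2: by analogy with the parent acetal that lacks the methyl group, the (5S) epimer 4 is assumed to be the one that crystallises with (+)-menthol; if the (5R) epimer crystallises instead, 4 is taken from the mother liquor by chromatography and the remainder is re-equilibrated with acid.
Remark 3: the C3 configuration of 6–9 (the endo adduct is drawn), the C10 configuration of 13 and the C8 configuration of 22 are immaterial, because these centres are removed or planarised later.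

**Step 1**
Reactants: 1 citraconic anhydride
Product: 2 5-hydroxy-3-methylfuran-2(5H)-one (racemic lactol)
Conditions: LiAlH(OtBu)3, THF, −20 → 0 °C; 1 M HCl work-up
Reagents that add atoms: none
Why: Regioselective hydride reduction of a cyclic anhydride to the lactol, in which the bulky alkoxyaluminium hydride should attack the less hindered carbonyl next to the vinylic CH and leave the carbonyl beside the methyl-bearing carbon as the lactone, any 4-methyl regioisomer being removed at the crystallisation of step 2.

**Step 2**
Reactants: 2 5-hydroxy-3-methylfuran-2(5H)-one; 3 (+)-menthol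
Product: 4 (5S)-3-methyl-5-[(1S,2R,5S)-menthyloxy]furan-2(5H)-one
Conditions: TsOH (cat.), toluene, reflux, Dean–Stark; crystallisation from hexane, mother liquor re-equilibrated with TsOH
Reagents that add atoms: none
Why: Acid-catalysed acetalisation of the lactol with the chiral alcohol should give both acetal epimers, which interconvert under acid, so that crystallisation with recycling funnels the material into the (5S) acetal whose stereocentre later becomes C6.

**Step 3**
Reactants: 4 (5S)-menthyloxybutenolide; 5 (E)-3-(tert-butyldimethylsilyloxy)-N,N-dimethylbuta-1,3-dien-1-amine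
Product: 6 cis-fused cycloadduct (C1 OTBS enol ether, C3 NMe2, C19 lactone carbonyl, C6 menthyl acetal)
Conditions: toluene, 90 °C, sealed tube
Reagents that add atoms: none
Why: Thermal Diels–Alder reaction in which the nucleophilic CH2 terminus of the aminosiloxydiene should bond to the butenolide β-carbon (C5) and the amino terminus to the methyl-bearing α-carbon (C4), while the diene adds to the face opposite the menthyloxy group, so that C4 and C5 are set cis-fused and in the absolute sense dictated by C6.

**Step 4**
Reactants: 6 cycloadduct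
Product: 7 C19,C6-diol (both CH2OH) with the C1 OTBS enol ether and C3 NMe2 intact
Conditions: LiAlH4, Et2O, 0 → 23 °C; aq. NaOH work-up
Reagents that add atoms: none
Why: Hydride reduction of the γ-alkoxy lactone, a masked aldehyde acid, should give the 1,4-diol and release menthol, while the silyl enol ether and the tertiary amine are inert to LiAlH4.

**Step 5**
Reactants: 7 diol
Product: 8 6,19-lactone (C6 carbonyl, C19H2–O)
Conditions: Ag2CO3 on Celite, toluene, reflux
Reagents that add atoms: none
Why: Oxidative lactonisation of a 1,4-diol (Fétizon oxidation) in which the less hindered C6 carbinol should be oxidised first, the hydroxy aldehyde closing onto the neopentyl C19 hydroxyl and being oxidised on to the lactone, so that C6 becomes the carbonyl and C19 stays CH2 under neutral conditions that spare the enol ether.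

**Step 6**
Reactants: 8 6,19-lactone
Product: 10 ring A enone (C1 ketone, C2=C3) fused to the 6-methoxy 6,19-acetal, via C6 lactol 9 (not isolated)
Conditions: iBu2AlH, CH2Cl2, −78 °C; then HCl in MeOH, −78 → 23 °C
Reagents that add atoms: methanol, CO
Why: Half-reduction of the lactone to the lactol followed by acid-catalysed acetalisation with methanol, with hydrolysis of the silyl enol ether and β-elimination of the protonated amine in the same medium to unveil the enone; methanol should enter C6 from the convex face, trans to C10, and a minor anomer would converge when C6 is re-set in steps 21 and 22.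

**Step 7**
Reactants: 10 enone acetal; 11 benzyl chloromethyl ether
Product: 13 C10-benzyloxymethyl enone acetal (both C10 epimers), via lithium dienolate 12 (not isolated)
Conditions: LiN(iPr)2, THF, −78 °C; then 11, −78 → −30 °C
Reagents that add atoms: none
Why: Kinetic α′-alkylation of an enone, where deprotonation can occur only at C10 because C4 is quaternary and offers no γ-proton, and the cross-conjugated dienolate is C-alkylated by the reactive chloromethyl ether to install C20.

**Step 8**
Reactants: 13 C10-benzyloxymethyl enone; 14 2-bromo-N,N-dimethylacetamide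
Product: 16 C10-quaternary enone amide (C20 up and C9 down), via lithium enolate 15 (not isolated)
Conditions: LiN(iPr)2, THF/DMPU, −78 °C; then 14, −78 → −30 °C
Reagents that add atoms: none
Why: Enolate alkylation forming the quaternary centre, in which the α-bromo amide should approach the planar C10 enolate from the convex face opposite the cis-fused tetrahydrofuran ring (anti to the C5–C6 bond), placing C9 down and leaving C20 up, while the low temperature suppresses loss of benzyloxide from the β-alkoxy enolate.

**Step 9**
Reactants: 16 quaternary enone amide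
Product: 17 C20 alcohol with C1 ketone and saturated ring A
Conditions: H2 (1 atm), Pd(OH)2/C, EtOAc/EtOH, 23 °C
Reagents that add atoms: none
Why: Heterogeneous hydrogenation should saturate the C2=C3 bond and hydrogenolyse the benzyl ether in one neutral operation that spares the acetal and the amide.

**Step 10**
Reactants: 17 hydroxy ketone
Product: 18 1,20-diol with the C1 hydroxyl down (trans to C20)
Conditions: Me4NBH(OAc)3, MeCN/AcOH, −30 °C
Reagents that add atoms: none
Why: Hydroxyl-directed reduction (Evans–Saksena), in which the borohydride binds to the C20 hydroxyl by ligand exchange and delivers hydride intramolecularly to the C1 carbonyl from the C20 face, so that the anti 1,3-diol with the C1 hydroxyl trans to C20 should result.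

**Step 11**
Reactants: 18 diol
Product: 19 1,20-bis(TBS) ether
Conditions: TBSOTf, 2,6-lutidine, CH2Cl2, 0 °C
Reagents that add atoms: tert-butyldimethylsilyl triflate, CC(C)(C)[Si](C)(C)OS(=O)(=O)C(F)(F)F
Why: Silyl ether formation with the silyl triflate, which is reactive enough to protect the hindered axial C1 hydroxyl as well as the primary one.

**Step 12**
Reactants: 19 bis(TBS) ether
Product: 20 C20 alcohol with C1 OTBS
Conditions: HF·pyridine, pyridine, THF, 0 °C
Reagents that add atoms: none
Why: Selective desilylation, the primary C20 silyl ether being cleaved much faster than the secondary C1 ether next to quaternary C10, under buffered conditions at 0 °C that should avoid acetal exchange and lactonisation onto the amide.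

**Step 13**
Reactants: 20 C20 alcohol; 21 methyl 2-oxocyclopentane-1-carboxylate
Product: 22 C20 2-oxocyclopentane-1-carboxylate (both C8 epimers)
Conditions: DMAP (cat.), 4 Å molecular sieves, toluene, 100 °C
Reagents that add atoms: none
Why: DMAP-catalysed transesterification of a β-keto ester, which runs through the acylketene and therefore tolerates the neopentyl alcohol, the C8 epimer mixture being of no consequence.

**Step 14**
Reactants: 22 keto ester amide
Product: 24 dispiro keto lactone amide, via dilithium bis-enolate 23 (not isolated)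
Conditions: LiN(iPr)2 (2.3 eq), THF, −78 → −30 °C; then Fe(acac)3 (2.2 eq), −78 → 23 °C, high dilution
Reagents that add atoms: none
Why: Two equivalents of LiN(iPr)2 should convert 22 into the bis-enolate 23 (the acidic C8–H first, then the C9 methylene of the amide), so that both C8 epimers merge in one planar enolate; one-electron oxidation of the more electron-rich amide enolate by trivalent iron gives a C9 radical that is captured at C8 of the neighbouring keto ester enolate, and a second equivalent of Fe(acac)3 oxidises the resulting radical anion to the 1,4-dicarbonyl product. The closest known reaction type is the intramolecular oxidative heterocoupling of an amide enolate with an ester enolate by Fe(acac)3 or a divalent copper carboxylate. The lactone ring closes in a 6-exo-trig mode (radical at C9, the enolate bond C8=C15 exocyclic to the new ring), helped by the quaternary C10 that holds both chains. C9 is controlled by C10: in the chair-like transition state the carbamoyl group should sit axial, anti to the bulkier C5 branch and gauche to C1, which places C11 cis to C1. C8 is controlled by the way the flat cyclopentenolate docks: its C14 methylene rather than the metal-bound C15 oxygen should lie beside the carbamoyl group, to minimise steric clash and opposed dipoles, which places C11 cis to C14 as the later C12–C13 closure requires. The step needs hetero- over homocoupling and C–C over C–O bonding, which the six-membered intramolecular geometry, the different oxidation potentials of the two enolates and high dilution should secure, whereas the facial preference at C8 remains to be confirmed by experiment.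

**Step 15**
Reactants: 24 dispiro keto lactone amide
Product: 27 C11 methyl ketone (C12 = CH3), via O-triflyl iminium triflate 25 (not isolated), via dimethyl ketiminium triflate 26 (not isolated)
Conditions: Tf2O, 2-fluoropyridine, CH2Cl2, −78 → 0 °C; MeMgBr (1.1 eq), −78 °C; aq. NaHCO3, 23 °C
Reagents that add atoms: methylmagnesium bromide, C[Mg]Br; water, O
Why: Electrophilic amide activation followed by Grignard addition, in which the amide oxygen as the most Lewis-basic site is triflylated selectively, the iminium triflate is far more electrophilic than the hindered C15 ketone or the lactone and should take up one methyl group at −78 °C, and hydrolysis of the ketiminium ion gives the methyl ketone without touching C9.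

**Step 16**
Reactants: 27 methyl ketone
Product: 28 ring D enone (C15 ketone, C16=C13)
Conditions: IBX, DMSO/fluorobenzene, 70 °C
Reagents that add atoms: none
Why: IBX-mediated α,β-dehydrogenation of a ketone, which can give only one enone because the ring D ketone alone has an α-CH2 (C16) with a β-hydrogen (C13), the methyl ketone having no β-hydrogen.

**Step 17**
Reactants: 28 ring D enone
Product: 30 tricyclic 11-ketone with C15 OTBS enol ether, via potassium enolate 29 (not isolated)
Conditions: KN(SiMe3)2, THF, −78 → −40 °C; then TBSCl, DMPU, −78 → 0 °C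
Reagents that add atoms: tert-butyldimethylsilyl chloride, CC(C)(C)[Si](C)(C)Cl
Why: Intramolecular Michael addition in which the kinetic enolate of the methyl ketone (C12) should add to C13 of the cyclopentenone through a six-membered transition state that is reachable only on the ring D face held next to C11, so that C13 is set by the tether, and silylation of the resulting C15 enolate keeps the two ketones distinct.

**Step 18**
Reactants: 30 tricyclic 11-ketone
Product: 31 11-alcohol (hydroxyl equatorial, anti to the C15–C16 bridge)
Conditions: NaBH4, MeOH/THF, −40 °C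
Reagents that add atoms: none
Why: Ketone reduction by NaBH4, which can touch only C11 while C15 is masked as the enol ether, and in which hydride should arrive from the side of the flat C15=C16 bridge because the opposite face is blocked by the axial C9–C10 bond, giving the equatorial hydroxyl of the target.

**Step 19**
Reactants: 31 11-alcohol
Product: 32 11-OTBS ether
Conditions: TBSOTf, 2,6-lutidine, CH2Cl2, −78 → 0 °C
Reagents that add atoms: tert-butyldimethylsilyl triflate, CC(C)(C)[Si](C)(C)OS(=O)(=O)C(F)(F)F
Why: Silyl ether formation at the secondary C11 hydroxyl, so that it is not acetylated in step 22.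

**Step 20**
Reactants: 32 silyl enol ether
Product: 35 16-methylene 15-ketone, via Mannich base 33 (not isolated), via trimethylammonium iodide 34 (not isolated)
Conditions: CH2=NMe2+ I−, CH2Cl2, 23 °C; then MeI; then aq. NaHCO3
Reagents that add atoms: dimethyl(methylene)ammonium iodide, C=[N+](C)C.[I-]
Why: α-Methylenation by a Mannich reaction of the silyl enol ether with the iminium salt at C16, quaternisation of the amine and base-induced β-elimination, which should give the exocyclic enone regiospecifically.

**Step 21**
Reactants: 35 methyl acetal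
Product: 36 C6 lactol (anomer mixture)
Conditions: AcOH/THF/H2O (3:1:1), 45 °C
Reagents that add atoms: water, O
Why: Acid-catalysed acetal hydrolysis through the ring oxocarbenium ion in a medium without nucleophilic counter-ions that could add to the enone, the hindered secondary silyl ethers being stable to aqueous acetic acid.

**Step 22**
Reactants: 36 lactol
Product: 37 6-acetate with the acetoxy group trans to C10
Conditions: Ac2O, pyridine, DMAP (cat.), CH2Cl2, 0 °C
Reagents that add atoms: acetic anhydride, CC(=O)OC(C)=O
Why: Acylation of the lactol hydroxyl, the only free hydroxyl, which should place the acetate on the convex face (cis to H5, trans to C10) as the more stable anomer.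

**Step 23**
Reactants: 37 bis(TBS) ether
Product: 38 target
Conditions: HF·pyridine, pyridine, THF, 0 → 23 °C
Reagents that add atoms: none
Why: Fluoride-mediated desilylation of both secondary silyl ethers under buffered conditions that should spare the acetoxy acetal, the exocyclic enone and the lactone.

**Compound list**

1 | citraconic anhydride | CC1=CC(=O)OC1=O | starting material
2 | 5-hydroxy-3-methylfuran-2(5H)-one (racemic lactol) | CC1=CC(O)OC1=O | intermediate
3 | (+)-menthol, (1S,2R,5S)-2-isopropyl-5-methylcyclohexan-1-ol | O[C@H]1C[C@@H](C)CC[C@@H]1C(C)C | starting material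
4 | (5S)-3-methyl-5-[(1S,2R,5S)-menthyloxy]furan-2(5H)-one | CC1=C[C@@H](O[C@H]2C[C@@H](C)CC[C@@H]2C(C)C)OC1=O | intermediate
5 | (E)-3-(tert-butyldimethylsilyloxy)-N,N-dimethylbuta-1,3-dien-1-amine | CN(C)/C=C/C(=C)O[Si](C)(C)C(C)(C)C | starting material
6 | cycloadduct: ring A cis-fused to the γ-lactone; C1 OTBS enol ether (C1=C2), C3 NMe2 up, C4 CH3 down and lactone carbonyl C19 up, C5 H down, C6 acetal carbon up with O-menthyl trans to C10 | CC(C)(C)[Si](C)(C)OC1=C[C@@H](N(C)C)[C@@]2(C)C(=O)O[C@H](O[C@H]3C[C@@H](C)CC[C@@H]3C(C)C)[C@H]2C1 | intermediate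
7 | diol: as 6 but C19 and C6 are both CH2OH (cis) | CC(C)(C)[Si](C)(C)OC1=C[C@@H](N(C)C)[C@@](C)(CO)[C@@H](CO)C1 | intermediate
8 | 6,19-lactone (C6 carbonyl, C19H2–O) with C1 OTBS enol ether and C3 NMe2 | CC(C)(C)[Si](C)(C)OC1=C[C@@H](N(C)C)[C@@]2(C)COC(=O)[C@H]2C1 | intermediate
9 | C6 lactol of 8 (anomer mixture) | CC(C)(C)[Si](C)(C)OC1=C[C@@H](N(C)C)[C@@]2(C)COC(O)[C@H]2C1 | intermediate
10 | ring A enone (C1 ketone, C2=C3) cis-fused to the 6-methoxytetrahydrofuran C19H2–O–C6H(OMe), OMe trans to C10 | O=C1C=C[C@@]2(C)CO[C@H](OC)[C@H]2C1 | intermediate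
11 | benzyl chloromethyl ether | ClCOCc1ccccc1 | starting material
12 | lithium dienolate of 10 (C1–OLi, C1=C10, C2=C3) | [Li+].[O-]C1C=C[C@@]2(C)CO[C@H](OC)[C@H]2C=1 | intermediate
13 | 10 with CH2OBn (C20) on C10, both C10 epimers | O=C1C=C[C@@]2(C)CO[C@H](OC)[C@H]2C1COCc1ccccc1 | intermediate
14 | 2-bromo-N,N-dimethylacetamide | CN(C)C(=O)CBr | starting material
15 | lithium enolate of 13 (C1–OLi, C1=C10) | [Li+].[O-]C1C=C[C@@]2(C)CO[C@H](OC)[C@H]2C=1COCc1ccccc1 | intermediate
16 | quaternary enone: C10 bears CH2OBn (C20, up) and CH2CONMe2 (C9, down) | CN(C)C(=O)C[C@]1(COCc2ccccc2)C(=O)C=C[C@@]3(C)CO[C@H](OC)[C@H]31 | intermediate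
17 | C20 alcohol with C1 ketone, ring A saturated | CN(C)C(=O)C[C@]1(CO)C(=O)CC[C@@]2(C)CO[C@H](OC)[C@H]21 | intermediate
18 | 1,20-diol, C1 hydroxyl down (trans to C20, cis to C9) | CN(C)C(=O)C[C@]1(CO)[C@H](O)CC[C@@]2(C)CO[C@H](OC)[C@H]21 | intermediate
19 | 1,20-bis(TBS) ether of 18 | CN(C)C(=O)C[C@]1(CO[Si](C)(C)C(C)(C)C)[C@H](O[Si](C)(C)C(C)(C)C)CC[C@@]2(C)CO[C@H](OC)[C@H]21 | intermediate
20 | C20 alcohol with C1 OTBS | CN(C)C(=O)C[C@]1(CO)[C@H](O[Si](C)(C)C(C)(C)C)CC[C@@]2(C)CO[C@H](OC)[C@H]21 | intermediate
21 | methyl 2-oxocyclopentane-1-carboxylate | COC(=O)C1CCCC1=O | starting material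
22 | key-step precursor: C20 2-oxocyclopentane-1-carboxylate of 20 (both C8 epimers), C9 arm as dimethylamide | CN(C)C(=O)C[C@]1(COC(=O)C3CCCC3=O)[C@H](O[Si](C)(C)C(C)(C)C)CC[C@@]2(C)CO[C@H](OC)[C@H]21 | intermediate
23 | dilithium bis-enolate of 22 (amide enolate C9=C11, keto ester enolate C8=C15) | [Li+].[Li+].CN(C)C([O-])=C[C@]1(COC(=O)C3=C([O-])CCC3)[C@H](O[Si](C)(C)C(C)(C)C)CC[C@@]2(C)CO[C@H](OC)[C@H]21 | intermediate
24 | dispiro keto lactone: lactone C7(=O)–O–C20 closed by C8–C9; C8 spiro to the cyclopentanone (C15 ketone); C9–H bears CONMe2 with C11 cis to C14 and to C1 | O=C1CCC[C@]12[C@@H](C(=O)N(C)C)[C@]3(COC2=O)[C@H](O[Si](C)(C)C(C)(C)C)CC[C@@]4(C)CO[C@H](OC)[C@H]43 | intermediate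
25 | O-triflyl iminium triflate of 24 | O=C1CCC[C@]12[C@@H](C(OS(=O)(=O)C(F)(F)F)=[N+](C)C)[C@]3(COC2=O)[C@H](O[Si](C)(C)C(C)(C)C)CC[C@@]4(C)CO[C@H](OC)[C@H]43.[O-]S(=O)(=O)C(F)(F)F | intermediate
26 | N,N-dimethyl ketiminium triflate (C11 bears CH3) | O=C1CCC[C@]12[C@@H](C(C)=[N+](C)C)[C@]3(COC2=O)[C@H](O[Si](C)(C)C(C)(C)C)CC[C@@]4(C)CO[C@H](OC)[C@H]43.[O-]S(=O)(=O)C(F)(F)F | intermediate
27 | C11 methyl ketone (C12 = CH3) | O=C1CCC[C@]12[C@@H](C(C)=O)[C@]3(COC2=O)[C@H](O[Si](C)(C)C(C)(C)C)CC[C@@]4(C)CO[C@H](OC)[C@H]43 | intermediate
28 | ring D enone (C15 ketone, C16=C13) with the C11 methyl ketone | O=C1C=CC[C@]12[C@@H](C(C)=O)[C@]3(COC2=O)[C@H](O[Si](C)(C)C(C)(C)C)CC[C@@]4(C)CO[C@H](OC)[C@H]43 | intermediate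
29 | potassium C15 enolate of the tricyclic Michael adduct (C12–C13 formed) | C1=C([O-])[C@]23C[C@H]1CC(=O)[C@H]2[C@]1(COC3=O)[C@H](O[Si](C)(C)C(C)(C)C)CC[C@@]2(C)CO[C@H](OC)[C@H]21.[K+] | intermediate
30 | tricyclic 11-ketone with C15 OTBS enol ether (C15=C16) | C1=C(O[Si](C)(C)C(C)(C)C)[C@]23C[C@H]1CC(=O)[C@H]2[C@]1(COC3=O)[C@H](O[Si](C)(C)C(C)(C)C)CC[C@@]2(C)CO[C@H](OC)[C@H]21 | intermediate
31 | 11-alcohol of 30 (hydroxyl equatorial, anti to the C15–C16 bridge) | C1=C(O[Si](C)(C)C(C)(C)C)[C@]23C[C@H]1C[C@@H](O)[C@H]2[C@]1(COC3=O)[C@H](O[Si](C)(C)C(C)(C)C)CC[C@@]2(C)CO[C@H](OC)[C@H]21 | intermediate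
32 | 11-OTBS ether of 31 | C1=C(O[Si](C)(C)C(C)(C)C)[C@]23C[C@H]1C[C@@H](O[Si](C)(C)C(C)(C)C)[C@H]2[C@]1(COC3=O)[C@H](O[Si](C)(C)C(C)(C)C)CC[C@@]2(C)CO[C@H](OC)[C@H]21 | intermediate
33 | Mannich base (C16–CH2NMe2, 15-ketone; C16 epimers) | CN(C)CC1C(=O)[C@]23C[C@H]1C[C@@H](O[Si](C)(C)C(C)(C)C)[C@H]2[C@]1(COC3=O)[C@H](O[Si](C)(C)C(C)(C)C)CC[C@@]2(C)CO[C@H](OC)[C@H]21 | intermediate
34 | trimethylammonium iodide of 33 | C[N+](C)(C)CC1C(=O)[C@]23C[C@H]1C[C@@H](O[Si](C)(C)C(C)(C)C)[C@H]2[C@]1(COC3=O)[C@H](O[Si](C)(C)C(C)(C)C)CC[C@@]2(C)CO[C@H](OC)[C@H]21.[I-] | intermediate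
35 | 16-methylene 15-ketone with 1,11-bis(OTBS) and 6-OMe | C=C1C(=O)[C@]23C[C@H]1C[C@@H](O[Si](C)(C)C(C)(C)C)[C@H]2[C@]1(COC3=O)[C@H](O[Si](C)(C)C(C)(C)C)CC[C@@]2(C)CO[C@H](OC)[C@H]21 | intermediate
36 | C6 lactol of 35 (anomer mixture) | C=C1C(=O)[C@]23C[C@H]1C[C@@H](O[Si](C)(C)C(C)(C)C)[C@H]2[C@]1(COC3=O)[C@H](O[Si](C)(C)C(C)(C)C)CC[C@@]2(C)COC(O)[C@H]21 | intermediate
37 | 6-acetate (OAc trans to C10) with 1,11-bis(OTBS) | C=C1C(=O)[C@]23C[C@H]1C[C@@H](O[Si](C)(C)C(C)(C)C)[C@H]2[C@]1(COC3=O)[C@H](O[Si](C)(C)C(C)(C)C)CC[C@@]2(C)CO[C@H](OC(C)=O)[C@H]21 | intermediate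
38 | target | C=C1C(=O)[C@]23C[C@H]1C[C@@H](O)[C@H]2[C@]1(COC3=O)[C@H](O)CC[C@@]2(C)CO[C@H](OC(C)=O)[C@H]21 | target

**Totals.** Total step count: 23. Longest linear sequence: 23 steps (1 → 38); compounds 3, 5, 11, 14 and 21 are commercial and enter directly.

**Steps most likely to fail**

Step 14. The bis-enolate may be consumed by homocoupling, by C–O bonding or by hydrogen abstraction, or the cyclopentenolate may dock with the wrong face so that C8 forms with C11 cis to C15. The fallback separates enolate formation from oxidation. Starting from 22, LiN(iPr)2 and TBSCl in THF/DMPU should give the bis(silyl) derivative F1 (C15 silyl enol ether and C11 O-silyl ketene N,O-acetal), which is isolated. Oxidation with (NH4)2Ce(NO3)6 and NaHCO3 in MeCN at −30 °C follows; the tetravalent cerium oxidises the electron-rich ketene aminal, the radical cation is captured at C8 of the silyl enol ether in the same 6-exo mode, and loss of both silyl groups returns the route to 24. This is the known oxidative cross-coupling of silyl enol ethers; being free of lithium aggregates, it may also show a different facial preference at C8.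

Step 15. The Grignard reagent may add to the C15 ketone or to the lactone, triflylation of the very hindered amide may be incomplete, or C9 may epimerise through a keteniminium ion. The fallback replaces the direct conversion by reduction, addition and oxidation with the ketone masked. Starting from 24, TBSOTf and Et3N should give the ring D silyl enol ether F2. Cp2Zr(H)Cl in THF reduces the tertiary amide to the aldehyde F3 without touching the lactone. MeMgBr at −78 °C adds only to the aldehyde to give the carbinol F4. Dess–Martin periodinane gives the methyl ketone F5. Saegusa–Ito oxidation of the silyl enol ether with Pd(OAc)2 (divalent palladium) in MeCN then delivers the enone and the route is rejoined at 28.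

Step 17. The C12 enolate may attack the lactone carbonyl C7 in a Claisen-type acylation, or proton transfer between the C15 enolate and the C11 ketone before silylation may erase the distinction between the two ketones. The fallback avoids free enolates. Starting from 28, pyrrolidine and AcOH in CH2Cl2 should effect the Michael addition through the enamine of the methyl ketone, which cannot acylate on the lactone, and give the 11,15-diketone F6. NaBH4 at −78 °C is expected to reduce the cyclohexanone C11 faster than the cyclopentanone C15 flanked by quaternary C8, giving the hydroxy ketone F7. TBSOTf and Et3N then silylate the C11 hydroxyl and convert the C15 ketone into its silyl enol ether, which rejoins the route at 32.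

**Further compounds**

F1 | step 14 | bis(silyl) derivative of 22 (C15 OTBS enol ether, C11 O-TBS ketene N,O-acetal) | CN(C)C(O[Si](C)(C)C(C)(C)C)=C[C@]1(COC(=O)C3=C(O[Si](C)(C)C(C)(C)C)CCC3)[C@H](O[Si](C)(C)C(C)(C)C)CC[C@@]2(C)CO[C@H](OC)[C@H]21
F2 | step 15 | ring D OTBS enol ether of 24 | CC(C)(C)[Si](C)(C)OC1=CCC[C@]12[C@@H](C(=O)N(C)C)[C@]3(COC2=O)[C@H](O[Si](C)(C)C(C)(C)C)CC[C@@]4(C)CO[C@H](OC)[C@H]43
F3 | step 15 | C11 aldehyde with ring D OTBS enol ether | CC(C)(C)[Si](C)(C)OC1=CCC[C@]12[C@@H](C=O)[C@]3(COC2=O)[C@H](O[Si](C)(C)C(C)(C)C)CC[C@@]4(C)CO[C@H](OC)[C@H]43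
F4 | step 15 | C11 methyl carbinol (C11 epimers) with ring D OTBS enol ether | CC(C)(C)[Si](C)(C)OC1=CCC[C@]12[C@@H](C(C)O)[C@]3(COC2=O)[C@H](O[Si](C)(C)C(C)(C)C)CC[C@@]4(C)CO[C@H](OC)[C@H]43
F5 | step 15 | C11 methyl ketone with ring D OTBS enol ether | CC(C)(C)[Si](C)(C)OC1=CCC[C@]12[C@@H](C(C)=O)[C@]3(COC2=O)[C@H](O[Si](C)(C)C(C)(C)C)CC[C@@]4(C)CO[C@H](OC)[C@H]43
F6 | step 17 | tricyclic 11,15-diketone | C1C(=O)[C@]23C[C@H]1CC(=O)[C@H]2[C@]1(COC3=O)[C@H](O[Si](C)(C)C(C)(C)C)CC[C@@]2(C)CO[C@H](OC)[C@H]21
F7 | step 17 | tricyclic 11-hydroxy 15-ketone | C1C(=O)[C@]23C[C@H]1C[C@@H](O)[C@H]2[C@]1(COC3=O)[C@H](O[Si](C)(C)C(C)(C)C)CC[C@@]2(C)CO[C@H](OC)[C@H]21
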